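## Retrosynthetic overview

1. Numbering used: oxolane O1, C2 (quaternary), C3 (CHBr), C4 (CH2), C5 (CH); side chain C1' (CBr) and C2' (CH2Cl). The C3 bromide is traced back to a C3 ketone (reduction, then SN2 with inversion), and the (E)-bromovinyl group to a silyl-capped alkyne (desilylation, hydrozirconation–bromination).
2. Key disconnection: the C4–C5 bond of the oxolan-3-one, made by a Petasis–Ferrier-type rearrangement of a 4-methylene-1,3-dioxolane. The dioxolane ring and its acetal C5–O(enol) bond are not in the target; they only hold C4 and C5 together and are consumed as the oxolane closes.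
3. Enabling feature: C5 sits between the ring oxygen O1 and the fully substituted C1' (no α-hydrogen), so it can be the carbon of a non-enolisable aldehyde and then of an oxocarbenium ion. C3–C4, next to the quaternary carbinol carbon C2, maps onto a terminal alkyne, which becomes the enol ether and then the enolate.
4. Stereochemistry: C2 comes from a Sharpless epoxidation of an enynol (then epoxy chloride to diynol). C1' comes from a second Sharpless epoxidation, stereospecific bromide opening and glycol cleavage. C5 is relayed in the key step from C2 (1,3) and C1' (1,2); C3 is set by reagent-controlled reduction and inversion.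
5. Order of ring formation: the temporary 1,3-dioxolane (step 11), then the oxolane (step 12) with loss of the dioxolane.

Key step: step 12

Remark: (E)-3-methylpent-2-en-4-yn-1-ol is used as the geometrically pure E isomer, and both enantiomers of diethyl tartrate are taken as commercial.

## Route

Step 1
Reactants: 1 (E)-3-methylpent-2-en-4-yn-1-ol
Product: 3 (E)-3-methyl-5-[tri(propan-2-yl)silyl]pent-2-en-4-yn-1-ol, via dilithium alkoxide acetylide 2 (not isolated)
Conditions: n-BuLi (2.1 equiv), THF, −78 °C; iPr3SiCl (1.05 equiv), −78 °C to rt; H2O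
Reagents that add atoms: chlorotri(propan-2-yl)silane, CC(C)[Si](Cl)(C(C)C)C(C)C
Why: Double deprotonation gives the alkoxide–acetylide dianion, whose acetylide carbon is silylated selectively by the hindered chlorosilane (C-silylation of a dianion), so the two alkynes of the later diynol can be told apart while the E-alkene is untouched.

Step 2
Reactants: 3 (E)-3-methyl-5-[tri(propan-2-yl)silyl]pent-2-en-4-yn-1-ol
Product: 4 [(2S,3S)-3-methyl-3-{[tri(propan-2-yl)silyl]ethynyl}oxiran-2-yl]methanol
Conditions: Ti(OiPr)4 (10 mol%), L-(+)-diethyl tartrate (12 mol%), t-BuOOH (2 equiv), 4 Å MS, CH2Cl2, −20 °C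
Reagents that add atoms: tert-butyl hydroperoxide, CC(C)(C)OO
Why: Sharpless asymmetric epoxidation of an E-trisubstituted allylic alcohol, in which the L-(+)-tartrate catalyst should deliver oxygen to the enantioface that gives the (2S,3S)-epoxide and so fixes the quaternary C–O centre that becomes ring C2, the hindered silyl alkyne being inert.

Step 3
Reactants: 4 [(2S,3S)-3-methyl-3-{[tri(propan-2-yl)silyl]ethynyl}oxiran-2-yl]methanol
Product: 5 (2R,3S)-2-(chloromethyl)-3-methyl-3-{[tri(propan-2-yl)silyl]ethynyl}oxirane
Conditions: PPh3, CCl4, NaHCO3, reflux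
Reagents that add atoms: tetrachloromethane, ClC(Cl)(Cl)Cl
Why: Appel chlorination of the primary alcohol under buffered conditions proceeds by SN2 at the CH2 group and leaves the epoxide and both stereocentres untouched.

Step 4
Reactants: 5 (2R,3S)-2-(chloromethyl)-3-methyl-3-{[tri(propan-2-yl)silyl]ethynyl}oxirane
Product: 6 (3R)-3-methyl-1-[tri(propan-2-yl)silyl]penta-1,4-diyn-3-ol
Conditions: LiN(iPr)2 (3.3 equiv), THF, −78 to −30 °C; H2O
Reagents that add atoms: none
Why: Base-induced fragmentation of a 2,3-epoxy chloride to a propargylic alcohol (double dehydrochlorination with β-opening of the epoxide) creates the terminal alkyne without ever breaking the C–O bond at the quaternary carbon, so its configuration is retained and the carbinol now carries two different alkynes (C–H and C–Si).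

Step 5
Reactants: 7 3-methylbut-2-en-1-yl acetate (prenyl acetate)
Product: 8 (E)-4-hydroxy-3-methylbut-2-en-1-yl acetate
Conditions: SeO2 (0.3 equiv), t-BuOOH (2.5 equiv), CH2Cl2, rt
Reagents that add atoms: tert-butyl hydroperoxide, CC(C)(C)OO (its oxygen is passed on through catalytic SeO2)
Why: Selenium dioxide allylic oxidation (ene reaction, then 2,3-sigmatropic shift) attacks the E-methyl group of the trisubstituted alkene and therefore should give the E-allylic alcohol.

Step 6
Reactants: 8 (E)-4-hydroxy-3-methylbut-2-en-1-yl acetate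
Product: 9 (E)-4-chloro-3-methylbut-2-en-1-yl acetate
Conditions: PPh3, CCl4, CH2Cl2, 40 °C
Reagents that add atoms: tetrachloromethane, ClC(Cl)(Cl)Cl
Why: Appel reaction, in which chloride displaces the alkoxyphosphonium group by SN2 at the primary allylic carbon and the alkene geometry is kept.

Step 7
Reactants: 9 (E)-4-chloro-3-methylbut-2-en-1-yl acetate
Product: 10 (E)-4-chloro-3-methylbut-2-en-1-ol
Conditions: K2CO3 (0.2 equiv), MeOH, 0 °C
Reagents that add atoms: none
Why: Base-catalysed transesterification with methanol should remove the acetate at 0 °C faster than methoxide displaces the allylic chloride.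

Step 8
Reactants: 10 (E)-4-chloro-3-methylbut-2-en-1-ol
Product: 11 [(2R,3S)-3-(chloromethyl)-3-methyloxiran-2-yl]methanol
Conditions: Ti(OiPr)4 (10 mol%), D-(−)-diethyl tartrate (12 mol%), t-BuOOH (2 equiv), 4 Å MS, CH2Cl2, −20 °C
Reagents that add atoms: tert-butyl hydroperoxide, CC(C)(C)OO
Why: Sharpless asymmetric epoxidation with the D-(−)-tartrate catalyst, which should attack the enantioface opposite to that of step 2 and give the (2R,3S)-epoxide, whose tertiary C–O bond is placed so that its inversion leads to the R tertiary bromide.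

Step 9
Reactants: 11 [(2R,3S)-3-(chloromethyl)-3-methyloxiran-2-yl]methanol
Product: 12 (2R,3R)-3-bromo-4-chloro-3-methylbutane-1,2-diol
Conditions: Ti(OiPr)4 (1.5 equiv), Et2NH2Br (1.5 equiv), CH2Cl2, 0 °C to rt
Reagents that add atoms: diethylammonium bromide, CC[NH2+]CC.[Br-]
Why: Titanium-assisted regioselective opening of a 2,3-epoxy alcohol at C3 by bromide, in which the chelated titanium alkoxide activates the distal C–O bond and bromide enters with inversion at the fully substituted carbon, so the tertiary bromide stereocentre (future C1') follows stereospecifically from the epoxide with the chlorine already in place.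

Step 10
Reactants: 12 (2R,3R)-3-bromo-4-chloro-3-methylbutane-1,2-diol
Product: 13 (2R)-2-bromo-3-chloro-2-methylpropanal
Conditions: NaIO4, CH2Cl2/H2O (pH 7 buffer), 0 °C
Reagents that add atoms: none
Why: Periodate glycol cleavage removes the terminal carbinol carbon and unveils the α-bromo aldehyde, whose quaternary stereocentre has no α-hydrogen and cannot epimerise.

Step 11
Reactants: 6 (3R)-3-methyl-1-[tri(propan-2-yl)silyl]penta-1,4-diyn-3-ol; 13 (2R)-2-bromo-3-chloro-2-methylpropanal
Product: 15 (4S)-2-[(2R)-2-bromo-1-chloropropan-2-yl]-4-methyl-5-methylidene-4-{[tri(propan-2-yl)silyl]ethynyl}-1,3-dioxolane as both C2 epimers, via hemiacetal 14 (not isolated)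
Conditions: Ph3PAuNTf2 (5 mol%), 13 (1.3 equiv), 4 Å MS, CH2Cl2, 0 °C to rt; Et3N quench, filtration through basic Al2O3
Reagents that add atoms: none
Why: Proposed new method: the tertiary propargylic alcohol should add reversibly to the electron-poor, non-enolisable α-bromo aldehyde, and the hemiacetal hydroxyl should then add 5-exo-dig (Markovnikov) to the terminal alkyne activated by the cationic monovalent gold catalyst, protodeauration giving the exocyclic enol ether while the hindered silyl alkyne stays out; the closest known reaction types are gold-catalysed 5-exo-dig hydroalkoxylation of alkynols and the silver- or copper-catalysed carboxylative cyclisation of tertiary propargylic alcohols with CO2 to 4-methylene-1,3-dioxolan-2-ones (the hemiacetal oxygen takes the part of the carbonate oxygen), and the new acetal centre needs no control because it is erased in step 12.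

Step 12
Reactants: 15 (4S)-2-[(2R)-2-bromo-1-chloropropan-2-yl]-4-methyl-5-methylidene-4-{[tri(propan-2-yl)silyl]ethynyl}-1,3-dioxolane
Product: 17 (2S,5R)-5-[(2R)-2-bromo-1-chloropropan-2-yl]-2-methyl-2-{[tri(propan-2-yl)silyl]ethynyl}oxolan-3-one, via aluminium enolate oxocarbenium zwitterion 16 (not isolated)
Conditions: Me2AlCl (2 equiv), CH2Cl2, −78 to −20 °C; aq. NaHCO3
Reagents that add atoms: none
Why: Me2AlCl binds the enol ether oxygen and breaks the acetal C–O bond that is not part of the target, giving an aluminium enolate tethered through C2–O1 to an (E)-oxocarbenium ion, whose carbon (C5) is then attacked by the enolate carbon (C4). The closest known reaction type is the aluminium-promoted Petasis–Ferrier rearrangement of 4-methylene-1,3-dioxolanes to oxolan-3-ones. The oxolane closes in a 5-(enolendo)-endo-trig mode, which is feasible here because cleavage of the dioxolane releases the two reacting termini already held in a 1,5-relationship. The new stereocentre C5 is controlled by the quaternary C2 in an envelope transition state with the methyl group pseudo-equatorial and the rod-like silylalkynyl group (small effective size) pseudo-axial, so the bulky C5 substituent should end up cis to the methyl group, and the Felkin–Anh preference of the α-bromo oxocarbenium ion (C–Br anti to the incoming enolate, CH2Cl next to O1) should point the same way. Both acetal epimers of 15 converge on the same ion pair, so only the facial selectivity at C5 matters. The step needs ionisation of the acetal C–O(enol) bond and not of the tertiary propargylic C–O bond, which is secured because only the acetal carbon has a second oxygen lone pair to stabilise the cation and the propargylic C–O bond lies orthogonal to the enol ether π-system.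

Step 13
Reactants: 17 (2S,5R)-5-[(2R)-2-bromo-1-chloropropan-2-yl]-2-methyl-2-{[tri(propan-2-yl)silyl]ethynyl}oxolan-3-one
Product: 18 (2S,3S,5R)-5-[(2R)-2-bromo-1-chloropropan-2-yl]-2-methyl-2-{[tri(propan-2-yl)silyl]ethynyl}oxolan-3-ol
Conditions: (R)-2-methyl-CBS-oxazaborolidine (0.3 equiv), catecholborane (1.8 equiv), toluene, −78 °C
Reagents that add atoms: none
Why: Corey–Bakshi–Shibata reduction, in which the ketone is flanked by a fully substituted carbon (large) and a CH2 group (small), so the (R)-oxazaborolidine should deliver hydride under catalyst control to the face syn to the C2 methyl group and give the (3S)-alcohol, trans to the methyl group and to the C5 side chain.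

Step 14
Reactants: 18 (2S,3S,5R)-5-[(2R)-2-bromo-1-chloropropan-2-yl]-2-methyl-2-{[tri(propan-2-yl)silyl]ethynyl}oxolan-3-ol
Product: 20 (2S,3R,5R)-3-bromo-5-[(2R)-2-bromo-1-chloropropan-2-yl]-2-methyl-2-{[tri(propan-2-yl)silyl]ethynyl}oxolane, via triflate 19 (not isolated)
Conditions: Tf2O (1.3 equiv), 2,6-lutidine (2.5 equiv), CH2Cl2, −78 °C; Bu4NBr (3 equiv), −78 to 0 °C
Reagents that add atoms: tetrabutylammonium bromide, CCCC[N+](CCCC)(CCCC)CCCC.[Br-]
Why: SN2 displacement of a secondary triflate by bromide with inversion, a reaction type known for furanoside triflates next to a fully substituted carbon, which should place bromine cis to the C2 methyl group and the C5 side chain, the non-basic ammonium bromide in a weakly polar solvent disfavouring E2 and ionisation.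

Step 15
Reactants: 20 (2S,3R,5R)-3-bromo-5-[(2R)-2-bromo-1-chloropropan-2-yl]-2-methyl-2-{[tri(propan-2-yl)silyl]ethynyl}oxolane
Product: 21 (2S,3R,5R)-3-bromo-5-[(2R)-2-bromo-1-chloropropan-2-yl]-2-ethynyl-2-methyloxolane
Conditions: Bu4NF (1.2 equiv), AcOH (1.2 equiv), THF, 0 °C
Reagents that add atoms: none
Why: Fluoride-induced protodesilylation of the alkynylsilane, buffered with acetic acid so that the medium stays too weakly basic for E2 loss of HBr from the secondary and tertiary bromides.

Step 16
Reactants: 21 (2S,3R,5R)-3-bromo-5-[(2R)-2-bromo-1-chloropropan-2-yl]-2-ethynyl-2-methyloxolane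
Product: 23 (2S,3R,5R)-3-bromo-5-[(2R)-2-bromo-1-chloropropan-2-yl]-2-[(E)-2-bromoethenyl]-2-methyloxolane, via alkenylzirconocene chloride 22 (not isolated)
Conditions: Cp2Zr(H)Cl (1.5 equiv), THF, rt; NBS (1.6 equiv), 0 °C
Reagents that add atoms: N-bromosuccinimide, BrN1C(=O)CCC1=O
Why: Hydrozirconation–bromination, in which syn addition of Zr–H places zirconium on the terminal carbon (the other alkyne carbon is attached to a quaternary centre) and bromodezirconation with retention should give the E-bromoalkene.

## Compound list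

1 | (E)-3-methylpent-2-en-4-yn-1-ol | OC/C=C(\C)C#C | starting material
2 | dilithium alkoxide acetylide of 1 | [Li]OC/C=C(\C)C#C[Li] | intermediate (not isolated)
3 | (E)-3-methyl-5-[tri(propan-2-yl)silyl]pent-2-en-4-yn-1-ol | OC/C=C(\C)C#C[Si](C(C)C)(C(C)C)C(C)C | intermediate
4 | [(2S,3S)-3-methyl-3-{[tri(propan-2-yl)silyl]ethynyl}oxiran-2-yl]methanol | OC[C@H]1[C@](C)(C#C[Si](C(C)C)(C(C)C)C(C)C)O1 | intermediate
5 | (2R,3S)-2-(chloromethyl)-3-methyl-3-{[tri(propan-2-yl)silyl]ethynyl}oxirane | ClC[C@H]1[C@](C)(C#C[Si](C(C)C)(C(C)C)C(C)C)O1 | intermediate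
6 | (3R)-3-methyl-1-[tri(propan-2-yl)silyl]penta-1,4-diyn-3-ol | C#C[C@](C)(C#C[Si](C(C)C)(C(C)C)C(C)C)O | intermediate
7 | 3-methylbut-2-en-1-yl acetate (prenyl acetate) | CC(C)=CCOC(C)=O | starting material
8 | (E)-4-hydroxy-3-methylbut-2-en-1-yl acetate | CC(=O)OC/C=C(\C)CO | intermediate
9 | (E)-4-chloro-3-methylbut-2-en-1-yl acetate | CC(=O)OC/C=C(\C)CCl | intermediate
10 | (E)-4-chloro-3-methylbut-2-en-1-ol | OC/C=C(\C)CCl | intermediate
11 | [(2R,3S)-3-(chloromethyl)-3-methyloxiran-2-yl]methanol | OC[C@@H]1[C@@](C)(CCl)O1 | intermediate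
12 | (2R,3R)-3-bromo-4-chloro-3-methylbutane-1,2-diol | C[C@](Br)(CCl)[C@H](O)CO | intermediate
13 | (2R)-2-bromo-3-chloro-2-methylpropanal | C[C@](Br)(CCl)C=O | intermediate
14 | (2R)-2-bromo-3-chloro-2-methyl-1-{[(3R)-3-methyl-1-[tri(propan-2-yl)silyl]penta-1,4-diyn-3-yl]oxy}propan-1-ol (hemiacetal, both C1 epimers) | C#C[C@](C)(C#C[Si](C(C)C)(C(C)C)C(C)C)OC(O)[C@@](C)(Br)CCl | intermediate (not isolated)
15 | (4S)-2-[(2R)-2-bromo-1-chloropropan-2-yl]-4-methyl-5-methylidene-4-{[tri(propan-2-yl)silyl]ethynyl}-1,3-dioxolane (both C2 epimers) | C=C1OC(O[C@@]1(C)C#C[Si](C(C)C)(C(C)C)C(C)C)[C@@](C)(Br)CCl | intermediate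
16 | aluminium enolate oxocarbenium zwitterion from 15 and Me2AlCl | C=C(O[Al-](C)(C)Cl)[C@](C)(C#C[Si](C(C)C)(C(C)C)C(C)C)[O+]=C[C@@](C)(Br)CCl | intermediate (not isolated)
17 | (2S,5R)-5-[(2R)-2-bromo-1-chloropropan-2-yl]-2-methyl-2-{[tri(propan-2-yl)silyl]ethynyl}oxolan-3-one | C[C@](Br)(CCl)[C@H]1CC(=O)[C@](C)(C#C[Si](C(C)C)(C(C)C)C(C)C)O1 | intermediate
18 | (2S,3S,5R)-5-[(2R)-2-bromo-1-chloropropan-2-yl]-2-methyl-2-{[tri(propan-2-yl)silyl]ethynyl}oxolan-3-ol | C[C@](Br)(CCl)[C@H]1C[C@H](O)[C@](C)(C#C[Si](C(C)C)(C(C)C)C(C)C)O1 | intermediate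
19 | (2S,3S,5R)-5-[(2R)-2-bromo-1-chloropropan-2-yl]-2-methyl-2-{[tri(propan-2-yl)silyl]ethynyl}oxolan-3-yl trifluoromethanesulfonate | C[C@](Br)(CCl)[C@H]1C[C@H](OS(=O)(=O)C(F)(F)F)[C@](C)(C#C[Si](C(C)C)(C(C)C)C(C)C)O1 | intermediate (not isolated)
20 | (2S,3R,5R)-3-bromo-5-[(2R)-2-bromo-1-chloropropan-2-yl]-2-methyl-2-{[tri(propan-2-yl)silyl]ethynyl}oxolane | C[C@](Br)(CCl)[C@H]1C[C@@H](Br)[C@](C)(C#C[Si](C(C)C)(C(C)C)C(C)C)O1 | intermediate
21 | (2S,3R,5R)-3-bromo-5-[(2R)-2-bromo-1-chloropropan-2-yl]-2-ethynyl-2-methyloxolane | C[C@](Br)(CCl)[C@H]1C[C@@H](Br)[C@](C)(C#C)O1 | intermediate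
22 | chlorobis(cyclopentadienyl)[(E)-2-{(2S,3R,5R)-3-bromo-5-[(2R)-2-bromo-1-chloropropan-2-yl]-2-methyloxolan-2-yl}ethenyl]zirconium | C[C@](Br)(CCl)[C@H]1C[C@@H](Br)[C@](C)(/C=C/[Zr](Cl)(C2C=CC=C2)C2C=CC=C2)O1 | intermediate (not isolated)
23 | (2S,3R,5R)-3-bromo-5-[(2R)-2-bromo-1-chloropropan-2-yl]-2-[(E)-2-bromoethenyl]-2-methyloxolane | C[C@](Br)(CCl)[C@H]1C[C@@H](Br)[C@](C)(/C=C/Br)O1 | target

## Step count and risks

Total steps: 16. Longest linear sequence: 12 steps (steps 5–10, then 11–16, from prenyl acetate 7); the other branch (steps 1–4, then 11–16) has 10.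

The three steps most likely to fail:

**Step 11 (carries the label).** The hindered hemiacetal may be present in too low a concentration, so that gold-catalysed hydration or Meyer–Schuster rearrangement of the propargylic alcohol outruns the cyclisation; the exocyclic enol ether may also isomerise into the ring. The fallback uses known reaction types only and sets out from epoxy alcohol 4 and aldehyde 13. Payne rearrangement and opening at the primary carbon with PhSeNa (from PhSeSePh and NaBH4, NaOH, t-BuOH/H2O) should give (2S,3S)-3-methyl-1-(phenylselanyl)-5-[tri(propan-2-yl)silyl]pent-4-yne-2,3-diol F1, with the quaternary C–O centre untouched. Acid-catalysed acetalisation of F1 with 13 (pyridinium p-toluenesulfonate, MgSO4, CH2Cl2) should give the seleno dioxolane F2. Oxidation (H2O2, then iPr2NH, toluene, 80 °C) and selenoxide syn-elimination, which has only the ring C–H available, should give enol acetal 15, where the route is rejoined; steps 3 and 4 are then not needed.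

**Step 12 (key step).** Ionisation of the electron-poor α-bromo acetal may be slow, the propargylic C–O bond may ionise instead, or facial selectivity at C5 may be poor. The fallback keeps the C4–C5 ring closure but replaces the enolate/oxocarbenium pair with a carbenoid, and sets out from 15. Ozonolysis (O3, CH2Cl2, −78 °C; Me2S) should give the dioxolanone F3. Reductive opening of its acylal C–O bond (Et3SiH, TiCl4, CH2Cl2, −78 °C) should give the α-alkoxy acid F4. Oxalyl chloride with catalytic DMF should give the acyl chloride F5, and diazomethane the diazoketone F6. Rh2(OAc)4 (1 mol%, CH2Cl2, rt) should then effect 1,5 C–H insertion of the rhodium carbenoid into the ether CH2 group activated by O1, closing the oxolan-3-one 17 with the same preference for the C5 substituent cis to the pseudo-equatorial methyl group.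

**Step 14.** The nucleophile must pass the cis C2 methyl group, so E2 elimination to the 2,5-dihydrofuran or a 1,2-shift from the ion pair may compete with substitution. The fallback sets out from ketone 17 and so also bypasses step 13. LiBH(s-Bu)3 (THF, −78 °C) should reduce under substrate control from the face anti to the C2 methyl group and the C5 side chain, giving the 3-epi alcohol F7. SOBr2 (Et2O, 0 °C, no amine base) should convert F7 into its bromosulfite F8, which collapses with retention (SNi, front-side delivery of bromide from the ion pair). No external nucleophile has to enter from the hindered side, and bromide 20 is reached.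

Further compounds
F1 | step 11 | (2S,3S)-3-methyl-1-(phenylselanyl)-5-[tri(propan-2-yl)silyl]pent-4-yne-2,3-diol | c1ccccc1[Se]C[C@@H](O)[C@@](C)(O)C#C[Si](C(C)C)(C(C)C)C(C)C
F2 | step 11 | (4S,5S)-2-[(2R)-2-bromo-1-chloropropan-2-yl]-4-methyl-5-[(phenylselanyl)methyl]-4-{[tri(propan-2-yl)silyl]ethynyl}-1,3-dioxolane (both C2 epimers) | c1ccccc1[Se]C[C@H]1OC(O[C@@]1(C)C#C[Si](C(C)C)(C(C)C)C(C)C)[C@@](C)(Br)CCl
F3 | step 12 | (5S)-2-[(2R)-2-bromo-1-chloropropan-2-yl]-5-methyl-5-{[tri(propan-2-yl)silyl]ethynyl}-1,3-dioxolan-4-one (both C2 epimers) | O=C1OC(O[C@@]1(C)C#C[Si](C(C)C)(C(C)C)C(C)C)[C@@](C)(Br)CCl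
F4 | step 12 | (2S)-2-[(2R)-2-bromo-3-chloro-2-methylpropoxy]-2-methyl-4-[tri(propan-2-yl)silyl]but-3-ynoic acid | OC(=O)[C@](C)(C#C[Si](C(C)C)(C(C)C)C(C)C)OC[C@@](C)(Br)CCl
F5 | step 12 | (2S)-2-[(2R)-2-bromo-3-chloro-2-methylpropoxy]-2-methyl-4-[tri(propan-2-yl)silyl]but-3-ynoyl chloride | ClC(=O)[C@](C)(C#C[Si](C(C)C)(C(C)C)C(C)C)OC[C@@](C)(Br)CCl
F6 | step 12 | (3S)-3-[(2R)-2-bromo-3-chloro-2-methylpropoxy]-1-diazo-3-methyl-5-[tri(propan-2-yl)silyl]pent-4-yn-2-one | [N-]=[N+]=CC(=O)[C@](C)(C#C[Si](C(C)C)(C(C)C)C(C)C)OC[C@@](C)(Br)CCl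
F7 | step 14 | (2S,3R,5R)-5-[(2R)-2-bromo-1-chloropropan-2-yl]-2-methyl-2-{[tri(propan-2-yl)silyl]ethynyl}oxolan-3-ol | C[C@](Br)(CCl)[C@H]1C[C@@H](O)[C@](C)(C#C[Si](C(C)C)(C(C)C)C(C)C)O1
F8 | step 14 | (2S,3R,5R)-5-[(2R)-2-bromo-1-chloropropan-2-yl]-2-methyl-2-{[tri(propan-2-yl)silyl]ethynyl}oxolan-3-yl bromosulfite | C[C@](Br)(CCl)[C@H]1C[C@@H](OS(=O)Br)[C@](C)(C#C[Si](C(C)C)(C(C)C)C(C)C)O1
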